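Slowness is where you start: ask whether the time allowed outlasts the slow tail of the left-handed substrate.

the same everywhere: left-handed substrate 20 mM; right-handed substrate 20 mM; gas 0.72 mM (held)
- elm: the very flask that is asked about, followed so far
- flask: time 15 d

- elm (time / d: left-handed substrate / %, left-handed product / %): 0.625: 17.1, 19.0; 1.25: 12.1, 27.1; 2.08: 7.2, 39.1; 2.50: 3.6, 39.9; 3.00: 4.5, 45.3; 4.00: 1.6, 49.1; 5.00: 0.3, 49.8

(standard deviation of a reading: 1 percentage point)

- coupling partner is single-handed; left-handed substrate and right-handed substrate are mirror images of each other, charged as a racemate, each of them at the stated concentration
- what was read earlier has a scatter of 1 percentage point, one standard deviation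
- at the start none of the gas is in solution
- the reaction counts as stopped when no species that holds the left-handed substrate and right-handed substrate together changes by six tenths of a point or more over the second half of the time
- the handed part of coupling partner does not stay in what it makes, so the products of the two hands are mirror images too

1. why nothing more happens at 15 d, or that something still does (it is still moving / all of the left-handed substrate has reacted / forward and back rates have come level)
2. part of the left-handed substrate and right-handed substrate together gone at 15 d
3. the left-handed product standing at 15 d, as a percentage of the left-handed substrate and right-handed substrate together charged

Take the elm readings of c(left-handed substrate) at 0.625 d and 4.00 d, and treat the fall between them as a pseudo-first-order tail. Divide the asked time by the time in which that tail falls by a factor e, and time drops out. This gives the tail number 10.5, a reading with the scatter of its two points. It means that a tail running from the start leaves exp(−number) of the charged left-handed substrate at the end, here 0.00267%, so my own reckoning is that this substrate is gone by then.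

Was one number enough? Carried back to the start, the tail gives 26.5%, less than the 50.0% charged, so a faster loss ran before the tail. The number is silent on that loss, and the right-handed substrate was never read, so I put conversion at no less than 50.0%.

The forecast says all of the left-handed substrate has reacted, with 50% gone and 50% of left-handed product. On the right-handed substrate it says: “I expect the single-handed partner to leave it essentially untouched”.

The flask gives all of the left-handed substrate has reacted, with >99.9% gone and 52.3% of left-handed product.

    coupling partner + left-handed substrate → left-handed product (k = 69.9 M⁻¹ h⁻¹)
    gas ⇌ coupling partner, rate k2*(csat - [coupling partner]) (kL = 66.7 h⁻¹)
    left-handed substrate ⇌ achiral form (K = 1.70, k = 0.344 h⁻¹)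
    coupling partner + right-handed substrate → right-handed product (k = 43.8 M⁻¹ h⁻¹)
    achiral form → waste (k = 0.00743 h⁻¹)
    right-handed substrate ⇌ achiral form (K = 1.70, k = 0.344 h⁻¹)

The tail number's 0.00267% stands against 0.0062% of charged left-handed substrate left in this flask. Scaled to the neighbouring flask, stopped at 4.0 d, it gives 6.03%, and that flask holds 4.6%. In this flask both substrates coupled with the coupling partner and exchanged with the achiral form, and at 1.50 d stood 31.5% left-handed product, 20.7% right-handed product and 18.9% achiral form. By 7.50 d the achiral form was down to 0.516%, and the flask ended with 52.3% left-handed product, 34.4% right-handed product and 13.3% waste.

Readings and results stem from a simulated flask on assumed constants; scatter was added.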